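**Retrosynthetic overview**

1. The aryl acetate and then the benzoate C–O bond are cut last: target 28 comes from dienol 23 and 4-acetoxy-3-methoxybenzoyl chloride 26 (from vanillic acid).
2. The strategy rests on one feature of the ten-membered carbocycle: the ester-bearing allylic CH (C1) is bonded directly to the CH that carries isopropyl (C10). With isopropyl read as isopropenyl, this C1(OH)–C10 pair next to C2=C3 is the homoallylic-alcohol retron of a [2,3]-Wittig shift. The other eight ring carbons, with two Z trisubstituted olefins in a 1,5-relationship, are an all-Z farnesyl chain oxidised at both termini.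
3. Key disconnection: the C1–C10 bond of dienol 22 leads back to the 13-membered all-Z diallylic ether 21 (ring contraction), which opens at one C–O bond to hydroxy allylic chloride 20.
4. Chain 20 is built linearly from nerol 1 via C6 aldehyde 6, by a Still–Gennari olefination, a two-carbon extension with tert-butyl acetate and a second Still–Gennari olefination.
5. Ring order: the oxacyclotridecatriene first (step 15, C–O bond), the cyclodecadiene second (step 16, C–C bond); the arene is attached last.

Key step: step 16

Assumption: the sense of induction of the homochiral lithium amide on this untested all-Z ether cannot be predicted, so the route is written with the amide enantiomer that gives the configuration drawn; a pilot run with Mosher ester analysis of 22 shows which one that is.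

Remarks: TBS = tert-butyldimethylsilyl. Ether 21 is numbered O1, C2 (CH2 next to C3–Me) through C13 (the nerol-derived OCH2). The C1 descriptor changes from S in 22 to R in 23, 27 and 28 only because the CIP ranking of C2 and C10 switches when isopropenyl becomes isopropyl; no bond at C1 is touched.

**Route**

Step 1
Reactants: 1 nerol
Product: 2 tert-butyl{[(2Z)-3,7-dimethylocta-2,6-dien-1-yl]oxy}dimethylsilane (neryl TBS ether)
Conditions: TBSCl, imidazole, DMF, 0 °C → rt
Reagents that add atoms: tert-butyldimethylsilyl chloride, CC(C)(C)[Si](C)(C)Cl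
Why: Imidazole-promoted silylation of the primary allylic alcohol masks this terminus for the chain-building steps and leaves the Z olefin untouched.

Step 2
Reactants: 2 neryl TBS ether
Product: 3 (6Z)-3-bromo-8-[(tert-butyldimethylsilyl)oxy]-2,6-dimethyloct-6-en-2-ol (racemic)
Conditions: NBS, THF/H2O, 0 °C
Reagents that add atoms: N-bromosuccinimide, O=C1CCC(=O)N1Br; water, O
Why: Electrophilic bromohydrin formation should occur at the remote, more electron-rich trisubstituted olefin rather than the one deactivated by the allylic oxygen, with water opening the bromonium ion at the tertiary carbon; the racemic CHBr centre is destroyed in step 4.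

Step 3
Reactants: 3 terminal bromohydrin
Product: 4 tert-butyl{[(2Z)-5-(3,3-dimethyloxiran-2-yl)-3-methylpent-2-en-1-yl]oxy}dimethylsilane (racemic)
Conditions: K2CO3, MeOH, rt
Reagents that add atoms: none
Why: Intramolecular Williamson (SN2) displacement of bromide by the neighbouring tertiary alkoxide closes the terminal epoxide under conditions that spare the silyl ether.

Step 4
Reactants: 4 terminal epoxide
Product: 6 (4Z)-6-[(tert-butyldimethylsilyl)oxy]-4-methylhex-4-enal, via vicinal diol 5 (not isolated)
Conditions: H5IO6, THF/Et2O, 0 °C, short reaction time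
Reagents that add atoms: water, O (its oxygen enters intermediate 5 only and leaves with the acetone)
Why: Periodic acid hydrates the epoxide and cleaves the glycol (oxidative glycol cleavage), excising acetone; brief exposure at 0 °C should leave the silyl ether and the Z olefin intact.

Step 5
Reactants: 6 (4Z)-6-(TBS-oxy)-4-methylhex-4-enal; 7 ethyl 2-[bis(2,2,2-trifluoroethoxy)phosphoryl]propanoate
Product: 8 ethyl (2Z,6Z)-8-[(tert-butyldimethylsilyl)oxy]-2,6-dimethylocta-2,6-dienoate
Conditions: KN(SiMe3)2, 18-crown-6, THF, −78 °C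
Reagents that add atoms: none
Why: Still–Gennari olefination: the electron-poor trifluoroethyl phosphonate with a crown-separated potassium ion eliminates from the kinetic adduct, which should give the Z α-methyl enoate (ester cis to the chain).

Step 6
Reactants: 8 (2Z,6Z)-dienoate
Product: 9 (2Z,6Z)-8-[(tert-butyldimethylsilyl)oxy]-2,6-dimethylocta-2,6-dien-1-ol
Conditions: iBu2AlH, CH2Cl2, −78 → 0 °C; aq. KNaC4H4O6 (potassium sodium tartrate)
Reagents that add atoms: none
Why: 1,2-Reduction of the enoate by the aluminium hydride gives the allylic alcohol without affecting olefin geometry or the silyl ether.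

Step 7
Reactants: 9 (2Z,6Z)-allylic alcohol
Product: 11 {[(2Z,6Z)-8-bromo-3,7-dimethylocta-2,6-dien-1-yl]oxy}(tert-butyl)dimethylsilane, via allylic mesylate 10 (not isolated)
Conditions: MsCl, Et3N, THF, −40 °C; then LiBr, THF, 0 °C
Reagents that add atoms: methanesulfonyl chloride, CS(=O)(=O)Cl (atoms kept in intermediate 10 only); lithium bromide, [Li+].[Br-]
Why: Sulfonylation followed by SN2 displacement with bromide under non-acidic conditions should give the primary allylic bromide without allylic transposition or Z/E scrambling.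

Step 8
Reactants: 11 (2Z,6Z)-allylic bromide; 12 tert-butyl acetate
Product: 13 tert-butyl (4Z,8Z)-10-[(tert-butyldimethylsilyl)oxy]-4,8-dimethyldeca-4,8-dienoate
Conditions: LiN(iPr)2, THF, −78 °C (enolate from 12); then 11, −78 → −20 °C
Reagents that add atoms: none
Why: SN2 alkylation of the pre-formed lithium ester enolate at the unhindered CH2Br adds the two carbons; the tert-butyl ester suppresses Claisen self-condensation and the substituted γ-carbon disfavours SN2' attack.

Step 9
Reactants: 13 tert-butyl dienoate
Product: 14 (4Z,8Z)-10-[(tert-butyldimethylsilyl)oxy]-4,8-dimethyldeca-4,8-dien-1-ol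
Conditions: LiAlH4, Et2O, 0 °C
Reagents that add atoms: none
Why: Complete hydride reduction of the ester to the primary alcohol is chosen over partial reduction of a tert-butyl ester because it is the more dependable way to the aldehyde oxidation level.

Step 10
Reactants: 14 primary alcohol
Product: 15 (4Z,8Z)-10-[(tert-butyldimethylsilyl)oxy]-4,8-dimethyldeca-4,8-dienal
Conditions: Dess–Martin periodinane, CH2Cl2, 0 °C → rt
Reagents that add atoms: none
Why: Dess–Martin oxidation stops cleanly at the aldehyde under near-neutral conditions that should not migrate the γ,δ-olefin or cleave the silyl ether.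

Step 11
Reactants: 15 (4Z,8Z)-dienal; 7 ethyl 2-[bis(2,2,2-trifluoroethoxy)phosphoryl]propanoate
Product: 16 ethyl (2Z,6Z,10Z)-12-[(tert-butyldimethylsilyl)oxy]-2,6,10-trimethyldodeca-2,6,10-trienoate
Conditions: KN(SiMe3)2, 18-crown-6, THF, −78 °C
Reagents that add atoms: none
Why: A second Still–Gennari olefination installs the third Z trisubstituted olefin, whose geometry later dictates the relative configuration of the two stereocentres.

Step 12
Reactants: 16 all-Z trienoate
Product: 17 (2Z,6Z,10Z)-12-[(tert-butyldimethylsilyl)oxy]-2,6,10-trimethyldodeca-2,6,10-trien-1-ol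
Conditions: iBu2AlH, CH2Cl2, −78 → 0 °C; aq. KNaC4H4O6
Reagents that add atoms: none
Why: 1,2-Reduction of the Z enoate gives the allylic alcohol with its CH2OH cis to the chain, the geometry being retained.

Step 13
Reactants: 17 all-Z mono-silylated triene diol
Product: 19 tert-butyl{[(2Z,6Z,10Z)-12-chloro-3,7,11-trimethyldodeca-2,6,10-trien-1-yl]oxy}dimethylsilane, via allylic mesylate 18 (not isolated)
Conditions: MsCl, 2,4,6-collidine, LiCl, DMF, 0 °C
Reagents that add atoms: methanesulfonyl chloride, CS(=O)(=O)Cl (atoms kept in intermediate 18 only); lithium chloride, [Li+].[Cl-]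
Why: In-situ mesylation and SN2 displacement by chloride in DMF with a hindered pyridine base converts the allylic alcohol into the chloride without rearrangement and without touching the silyl ether.

Step 14
Reactants: 19 silyl-protected allylic chloride
Product: 20 (2Z,6Z,10Z)-12-chloro-3,7,11-trimethyldodeca-2,6,10-trien-1-ol
Conditions: HF·pyridine, pyridine, THF, 0 °C → rt
Reagents that add atoms: none
Why: Si–F bond formation drives the desilylation in a buffered, non-basic and weakly nucleophilic medium, so the allylic chloride and the three olefins should survive.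

Step 15
Reactants: 20 all-Z hydroxy allylic chloride
Product: 21 (3Z,7Z,11Z)-3,7,11-trimethyl-1-oxacyclotrideca-3,7,11-triene
Conditions: NaH, THF, reflux; slow syringe-pump addition of 20, high dilution (about 0.005 M)
Reagents that add atoms: none
Why: Intramolecular Williamson etherification: slow addition keeps the alkoxide dilute so that SN2 closure of the 13-membered ring at the primary allylic chloride outruns oligomerisation, helped by the three Z olefins that fold the chain.

Step 16
Reactants: 21 13-membered all-Z diallylic ether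
Product: 22 (1S,2Z,6Z,10S)-3,7-dimethyl-10-(prop-1-en-2-yl)cyclodeca-2,6-dien-1-ol
Conditions: C2-symmetric bis(1-phenylethyl)amine (the enantiomer that delivers 1S,10S), n-BuLi, THF, 0 °C; then 21, −78 → −20 °C; aq. NH4Cl at −78 °C
Reagents that add atoms: none
Why: The homochiral lithium amide removes one of the two enantiotopic protons on C13 (the OCH2 next to the nerol-derived C12=C11 olefin), and the α-oxy allyl lithium bonds through C13 to C4, the CH terminus of the O1–C2–C3(Me)=C4 allyl ether, in a five-membered envelope while O1–C2 breaks and C3=C2 becomes the exocyclic isopropenyl olefin, i.e. a [2,3]-Wittig sigmatropic shift. The closest known chemistry is the [2,3]-Wittig ring contraction of 13-membered farnesol-derived diallylic ethers to cyclodecadienols and its enantioselective form with lithium bis(1-phenylethyl)amide on 13-membered propargylic allylic ethers. The ten-membered carbocycle (C13, C12 to C5, C4) closes transannularly by this concerted C–C bond formation inside the existing macrocycle, a 13 → 10 ring contraction and not an end-to-end cyclisation. The relative configuration (hydroxyl and isopropenyl cis on the ring, syn in the Wittig sense) should follow from the Z geometry of C3=C4, which places C5 on the O1 side of the envelope and pushes the vinyl substituent of the carbanion exo, away from the C3 methyl; the absolute configuration follows from which C13 proton the amide takes, hence the pilot run to fix the amine enantiomer. The step needs site selectivity for C13 over C2, secured because a C2 anion could rearrange only onto the fully substituted C11 to build a quaternary centre, and it needs [2,3] over [1,2] shift with no anionic oxy-Cope of the lithium 1,5-dien-3-olate formed, both secured by the low temperature, the lithium counter-ion and the cold quench.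

Step 17
Reactants: 22 isopropenyl dienol
Product: 23 (1R,2Z,6Z,10S)-3,7-dimethyl-10-(propan-2-yl)cyclodeca-2,6-dien-1-ol
Conditions: H2 (1 atm), RhCl(PPh3)3 (cat.), toluene, rt
Reagents that add atoms: none
Why: Homogeneous hydrogenation with RhCl(PPh3)3 is strongly sensitive to olefin substitution, so the 1,1-disubstituted isopropenyl group should be saturated while both trisubstituted ring olefins remain, and the neutral medium avoids acid-triggered transannular cyclisation; no stereocentre is created or touched.

Step 18
Reactants: 24 vanillic acid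
Product: 25 4-acetoxy-3-methoxybenzoic acid
Conditions: Ac2O, pyridine, rt; then H2O
Reagents that add atoms: acetic anhydride, CC(=O)OC(C)=O
Why: Acetylation of the phenol blocks self-acylation in the acid chloride step and gives an ester that can later be removed in the presence of the benzoate.

Step 19
Reactants: 25 4-acetoxy-3-methoxybenzoic acid
Product: 26 4-acetoxy-3-methoxybenzoyl chloride
Conditions: (COCl)2, DMF (cat.), CH2Cl2, 0 °C → rt
Reagents that add atoms: oxalyl chloride, O=C(Cl)C(=O)Cl
Why: DMF-catalysed (Vilsmeier-type) chlorination converts the acid into the acid chloride with only gaseous by-products and without disturbing the aryl acetate.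

Step 20
Reactants: 23 isopropyl dienol; 26 4-acetoxy-3-methoxybenzoyl chloride
Product: 27 (1R,2Z,6Z,10S)-3,7-dimethyl-10-(propan-2-yl)cyclodeca-2,6-dien-1-yl 4-acetoxy-3-methoxybenzoate
Conditions: Et3N, DMAP (cat.), CH2Cl2, 0 °C → rt
Reagents that add atoms: none
Why: DMAP-catalysed acylation of the hindered secondary allylic alcohol proceeds with retention because the C1–O bond is not broken, and this ester is the stage at which enantiomeric purity can be raised by recrystallisation or preparative chiral chromatography if required.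

Step 21
Reactants: 27 O-acetylvanillate ester
Product: 28 (1R,2Z,6Z,10S)-3,7-dimethyl-10-(propan-2-yl)cyclodeca-2,6-dien-1-yl 4-hydroxy-3-methoxybenzoate (target CNP0306317.1)
Conditions: pyrrolidine, CH2Cl2, 0 °C; aq. NH4Cl
Reagents that add atoms: none
Why: Chemoselective aminolysis: the aryl acetate, with its phenoxide leaving group, should react with pyrrolidine far faster than the hindered, electron-rich benzoate of the secondary alcohol.

**Compound list**

1 | nerol | OC/C=C(/C)CCC=C(C)C | starting material
2 | tert-butyl{[(2Z)-3,7-dimethylocta-2,6-dien-1-yl]oxy}dimethylsilane | CC(C)(C)[Si](C)(C)OC/C=C(/C)CCC=C(C)C | intermediate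
3 | (6Z)-3-bromo-8-[(tert-butyldimethylsilyl)oxy]-2,6-dimethyloct-6-en-2-ol (racemic) | CC(C)(C)[Si](C)(C)OC/C=C(/C)CCC(Br)C(C)(C)O | intermediate
4 | tert-butyl{[(2Z)-5-(3,3-dimethyloxiran-2-yl)-3-methylpent-2-en-1-yl]oxy}dimethylsilane (racemic) | CC(C)(C)[Si](C)(C)OC/C=C(/C)CCC1OC1(C)C | intermediate
5 | (6Z)-8-[(tert-butyldimethylsilyl)oxy]-2,6-dimethyloct-6-ene-2,3-diol (racemic, not isolated) | CC(C)(C)[Si](C)(C)OC/C=C(/C)CCC(O)C(C)(C)O | intermediate
6 | (4Z)-6-[(tert-butyldimethylsilyl)oxy]-4-methylhex-4-enal | CC(C)(C)[Si](C)(C)OC/C=C(/C)CCC=O | intermediate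
7 | ethyl 2-[bis(2,2,2-trifluoroethoxy)phosphoryl]propanoate | CCOC(=O)C(C)P(=O)(OCC(F)(F)F)OCC(F)(F)F | starting material
8 | ethyl (2Z,6Z)-8-[(tert-butyldimethylsilyl)oxy]-2,6-dimethylocta-2,6-dienoate | CC(C)(C)[Si](C)(C)OC/C=C(/C)CC/C=C(/C)C(=O)OCC | intermediate
9 | (2Z,6Z)-8-[(tert-butyldimethylsilyl)oxy]-2,6-dimethylocta-2,6-dien-1-ol | CC(C)(C)[Si](C)(C)OC/C=C(/C)CC/C=C(/C)CO | intermediate
10 | (2Z,6Z)-8-[(tert-butyldimethylsilyl)oxy]-2,6-dimethylocta-2,6-dien-1-yl methanesulfonate (not isolated) | CC(C)(C)[Si](C)(C)OC/C=C(/C)CC/C=C(/C)COS(C)(=O)=O | intermediate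
11 | {[(2Z,6Z)-8-bromo-3,7-dimethylocta-2,6-dien-1-yl]oxy}(tert-butyl)dimethylsilane | CC(C)(C)[Si](C)(C)OC/C=C(/C)CC/C=C(/C)CBr | intermediate
12 | tert-butyl acetate | CC(=O)OC(C)(C)C | starting material
13 | tert-butyl (4Z,8Z)-10-[(tert-butyldimethylsilyl)oxy]-4,8-dimethyldeca-4,8-dienoate | CC(C)(C)[Si](C)(C)OC/C=C(/C)CC/C=C(/C)CCC(=O)OC(C)(C)C | intermediate
14 | (4Z,8Z)-10-[(tert-butyldimethylsilyl)oxy]-4,8-dimethyldeca-4,8-dien-1-ol | CC(C)(C)[Si](C)(C)OC/C=C(/C)CC/C=C(/C)CCCO | intermediate
15 | (4Z,8Z)-10-[(tert-butyldimethylsilyl)oxy]-4,8-dimethyldeca-4,8-dienal | CC(C)(C)[Si](C)(C)OC/C=C(/C)CC/C=C(/C)CCC=O | intermediate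
16 | ethyl (2Z,6Z,10Z)-12-[(tert-butyldimethylsilyl)oxy]-2,6,10-trimethyldodeca-2,6,10-trienoate | CC(C)(C)[Si](C)(C)OC/C=C(/C)CC/C=C(/C)CC/C=C(/C)C(=O)OCC | intermediate
17 | (2Z,6Z,10Z)-12-[(tert-butyldimethylsilyl)oxy]-2,6,10-trimethyldodeca-2,6,10-trien-1-ol | CC(C)(C)[Si](C)(C)OC/C=C(/C)CC/C=C(/C)CC/C=C(/C)CO | intermediate
18 | (2Z,6Z,10Z)-12-[(tert-butyldimethylsilyl)oxy]-2,6,10-trimethyldodeca-2,6,10-trien-1-yl methanesulfonate (not isolated) | CC(C)(C)[Si](C)(C)OC/C=C(/C)CC/C=C(/C)CC/C=C(/C)COS(C)(=O)=O | intermediate
19 | tert-butyl{[(2Z,6Z,10Z)-12-chloro-3,7,11-trimethyldodeca-2,6,10-trien-1-yl]oxy}dimethylsilane | CC(C)(C)[Si](C)(C)OC/C=C(/C)CC/C=C(/C)CC/C=C(/C)CCl | intermediate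
20 | (2Z,6Z,10Z)-12-chloro-3,7,11-trimethyldodeca-2,6,10-trien-1-ol | OC/C=C(/C)CC/C=C(/C)CC/C=C(/C)CCl | intermediate
21 | (3Z,7Z,11Z)-3,7,11-trimethyl-1-oxacyclotrideca-3,7,11-triene | C1/C=C(/C)CC/C=C(/C)CC/C=C(/C)CO1 | intermediate
22 | (1S,2Z,6Z,10S)-3,7-dimethyl-10-(prop-1-en-2-yl)cyclodeca-2,6-dien-1-ol | O[C@H]1/C=C(/C)CC/C=C(/C)CC[C@H]1C(C)=C | intermediate
23 | (1R,2Z,6Z,10S)-3,7-dimethyl-10-(propan-2-yl)cyclodeca-2,6-dien-1-ol | O[C@H]1/C=C(/C)CC/C=C(/C)CC[C@H]1C(C)C | intermediate
24 | vanillic acid | COc1cc(C(=O)O)ccc1O | starting material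
25 | 4-acetoxy-3-methoxybenzoic acid | COc1cc(C(=O)O)ccc1OC(C)=O | intermediate
26 | 4-acetoxy-3-methoxybenzoyl chloride | COc1cc(C(=O)Cl)ccc1OC(C)=O | intermediate
27 | (1R,2Z,6Z,10S)-3,7-dimethyl-10-(propan-2-yl)cyclodeca-2,6-dien-1-yl 4-acetoxy-3-methoxybenzoate | COc1cc(C(=O)O[C@H]2/C=C(/C)CC/C=C(/C)CC[C@H]2C(C)C)ccc1OC(C)=O | intermediate
28 | (1R,2Z,6Z,10S)-3,7-dimethyl-10-(propan-2-yl)cyclodeca-2,6-dien-1-yl 4-hydroxy-3-methoxybenzoate | COc1cc(C(=O)O[C@H]2/C=C(/C)CC/C=C(/C)CC[C@H]2C(C)C)ccc1O | target

**Totals**

Total step count: 21.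
Longest linear sequence: 19 steps (steps 1 to 17, then 20 and 21, from nerol).

**Steps most likely to fail**

1. Step 16. Proton abstraction by the bulky amide may not distinguish well enough between the two enantiotopic C13 hydrogens, or may be diverted in part to C2, so that the ring-contracted carbinol forms with low enantiomeric purity or with isomeric material. The fallback sets out from 21 and gives up asymmetric deprotonation in favour of resolution. Ether 21 is contracted with the small achiral base n-BuLi in THF at −78 °C, the conditions under which deprotonation at the OCH2 next to the CH= olefin is the established course for the all-E ethers, to give the racemic cis-dienol F1. Esterification with (2S)-2-methoxy-2-phenylacetic acid (dicyclohexylcarbodiimide, DMAP cat., CH2Cl2) gives the (2S)-2-methoxy-2-phenylacetate of the (1S,10S)-alcohol F2 and the (2S)-2-methoxy-2-phenylacetate of the (1R,10R)-alcohol F3. These are separated by chromatography and assigned by the NMR shielding model for such esters. Methanolysis of F2 (K2CO3, MeOH) returns to the route at 22.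

2. Step 15. Intermolecular etherification, or loss of chloride by elimination or SN2' attack, may outrun closure of the 13-membered ring. The fallback sets out from 17 and reverses the roles of the two termini, so that the 2-methylallylic alkoxide attacks a neryl-type chloride. Acetylation of 17 (Ac2O, pyridine) gives the silyl ether acetate F4. Desilylation with HF·pyridine gives the hydroxy acetate F5. Corey–Kim chlorination (N-chlorosuccinimide, Me2S, CH2Cl2, −20 → 0 °C) gives the chloro acetate F6. Reductive removal of the acetate (iBu2AlH, CH2Cl2, −78 °C) gives the isomeric hydroxy chloride F7. F7 is cyclised by slow addition to NaH in THF and rejoins the route at 21.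

3. Step 17. Hydrogen uptake may continue into the ring olefins, or the rhodium catalyst may migrate them, before the isopropenyl group is consumed. The fallback sets out from 22 and replaces hydrogenation by hydroboration and deoxygenation. The hindered borane 9-borabicyclo[3.3.1]nonane (THF, 0 °C → rt, then NaOH/H2O2) attacks only the 1,1-disubstituted olefin and gives the primary-secondary diol F8, as a mixture of epimers at the side-chain carbon that later becomes achiral. Selective sulfonylation of the primary hydroxyl (TsCl, pyridine, 0 °C) gives the monotosylate F9. Hydride displacement with LiBHEt3 in THF at 0 °C turns CH2OTs into CH3 and returns to the route at 23.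

**Further compounds**

F1 | step 16 | racemic cis-3,7-dimethyl-10-(prop-1-en-2-yl)cyclodeca-2,6-dien-1-ol (1S,10S and 1R,10R) | O[C@H]1/C=C(/C)CC/C=C(/C)CC[C@H]1C(C)=C.O[C@@H]1/C=C(/C)CC/C=C(/C)CC[C@@H]1C(C)=C
F2 | step 16 | (1S,2Z,6Z,10S)-3,7-dimethyl-10-(prop-1-en-2-yl)cyclodeca-2,6-dien-1-yl (2S)-2-methoxy-2-phenylacetate | CO[C@H](C(=O)O[C@H]1/C=C(/C)CC/C=C(/C)CC[C@H]1C(C)=C)c1ccccc1
F3 | step 16 | (1R,2Z,6Z,10R)-3,7-dimethyl-10-(prop-1-en-2-yl)cyclodeca-2,6-dien-1-yl (2S)-2-methoxy-2-phenylacetate | CO[C@H](C(=O)O[C@@H]1/C=C(/C)CC/C=C(/C)CC[C@@H]1C(C)=C)c1ccccc1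
F4 | step 15 | (2Z,6Z,10Z)-12-[(tert-butyldimethylsilyl)oxy]-2,6,10-trimethyldodeca-2,6,10-trien-1-yl acetate | CC(C)(C)[Si](C)(C)OC/C=C(/C)CC/C=C(/C)CC/C=C(/C)COC(C)=O
F5 | step 15 | (2Z,6Z,10Z)-12-hydroxy-2,6,10-trimethyldodeca-2,6,10-trien-1-yl acetate | OC/C=C(/C)CC/C=C(/C)CC/C=C(/C)COC(C)=O
F6 | step 15 | (2Z,6Z,10Z)-12-chloro-2,6,10-trimethyldodeca-2,6,10-trien-1-yl acetate | ClC/C=C(/C)CC/C=C(/C)CC/C=C(/C)COC(C)=O
F7 | step 15 | (2Z,6Z,10Z)-12-chloro-2,6,10-trimethyldodeca-2,6,10-trien-1-ol | ClC/C=C(/C)CC/C=C(/C)CC/C=C(/C)CO
F8 | step 17 | (1R,2Z,6Z,10S)-10-(1-hydroxypropan-2-yl)-3,7-dimethylcyclodeca-2,6-dien-1-ol (side-chain epimers) | O[C@H]1/C=C(/C)CC/C=C(/C)CC[C@H]1C(C)CO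
F9 | step 17 | 2-[(1S,2R,3Z,7Z)-2-hydroxy-4,8-dimethylcyclodeca-3,7-dien-1-yl]propyl 4-methylbenzenesulfonate (side-chain epimers) | O[C@H]1/C=C(/C)CC/C=C(/C)CC[C@H]1C(C)COS(=O)(=O)c1ccc(C)cc1
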